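In a one-step world, a partner consumed by a species held at a constant concentration decays exponentially, with an exponent of rate constant times concentration times time. In this flask the capture agent is that partner. Its loss is pseudo-first-order in the capture agent, with [single product] as the multiplier, and a changing [single product] only replaces the concentration by its time mean.

in all of them: substrate 0.20 M

| run | reagent | capture agent | remark | time |
|---|---|---|---|---|
| eta | 1.8 equiv | 0.20 M | run made earlier |  |
| alpha | 4.6 equiv | 0.20 M | run made earlier |  |
| Monday's | 3.00 equiv | 0.200 M |  | 6.0 min |
| Wednesday's | 1.50 equiv | 0.200 M |  | 6.0 min |
| Tuesday's | 1.20 equiv | 0.200 M |  | 6.0 min |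

| run | time / min | single product / % | double product / % |
|---|---|---|---|
| eta | 0.500 | 13 | 2 |
| eta | 0.667 | 14 | 4 |
| eta | 1.00 | 15 | 4 |
| eta | 1.50 | 9 | 7 |
| eta | 2.50 | 10 | 10 |
| eta | 4.00 | 9 | 5 |
| eta | 6.00 | 7 | 6 |
| alpha | 0.500 | 24 | 11 |
| alpha | 0.667 | 23 | 17 |
| alpha | 1.00 | 20 | 22 |
| alpha | 1.50 | 13 | 25 |
| alpha | 2.50 | 11 | 28 |
| alpha | 4.00 | 4 | 23 |
| alpha | 6.00 | 7 | 18 |

(readings scatter by 1.5 percentage points)

* which of these holds the largest part of the substrate at the end of Monday's (double product / single product / substrate)
* which of these holds the largest part of the substrate at the end of Wednesday's (double product / single product / substrate)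
* which of these holds the largest part of the substrate at the end of Tuesday's (double product / single product / substrate)
* single product at the end of Wednesday's, in percent of the substrate charged

- steps that have been proposed: substrate + reagent -> single product; reagent + single product <-> double product; single product + capture agent -> trapped intermediate

Capture agent and substrate are charged equally (0.200 M, 0.20 M) and each trapping takes one single product, so the capture left, in percent, equals substrate plus single plus double. I count no substrate in alpha from 2.50 min. The sum of single and double then falls from 39.0% to 25.0% at 6.00 min, and I integrate the single readings by trapezoids:

k = ln(capture before / capture after) / (mean [single product] × time) = 9.99 M⁻¹ min⁻¹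

This k is my trapping constant, and the ladder follows from it.

At full charge a single product lives 0.500 min, and eta already reads 13% at 0.500 min. Integrating eta's single readings gives:

capture left in eta = 32.6%

The life therefore lengthens to 1.53 min, which is shorter than the 6.0 min of the run, so I treat the single product as a resting state that follows its feed. My capture left in eta stands above the 13.0% of single and double read there at 6.00 min, so by my balance eta still holds substrate at that time, though the size of this difference carries the scatter of the readings.

Wednesday's and Tuesday's carry less reagent than eta, so I put substrate first in both. Monday's leans towards alpha, where double reads 18% against single 7%, so I put double first. Eta's reagent lies closer to Wednesday's than alpha's does, so I take eta's reading of 7% single at 6.00 min as my number for Wednesday's.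

The forecast says double product, substrate, substrate and 7.5%, a little above my number, on the ground that “low-equivalent runs starve and substrate lingers”.

Wednesday's ends at 6.97% single product, made at 0.877 of the rate at which it is used; the largest holders are double product, substrate and substrate on Monday's, Wednesday's and Tuesday's.

    substrate + reagent → single product (k = 0.0330 M⁻¹ s⁻¹)
    reagent + single product ⇌ double product (K = 4.20 M⁻¹, k = 0.0270 M⁻¹ s⁻¹)
    single product + capture agent → trapped intermediate (k = 0.200 M⁻¹ s⁻¹)

From 45.6% of capture agent at 3.00 min, my constant and the mean single carry Wednesday's to 27.9% at 6.00 min, and the flask holds 25.6%. The same step takes Tuesday's from 51.2% to 33.8%, and that flask holds 31.5%.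

The earlier runs and the new flask are calculated on assumed constants, noise included.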